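**Retrosynthetic overview**

1. Enabling feature: the oxolane ring is meso, with a mirror plane through O1 and the midpoint of C3–C4. Both aryl-bearing carbons C2 and C5 are bonded to O1, so each is a latent cyclic oxocarbenium carbon (a masked meso-succinaldehyde). Each catechol ring is most nucleophilic at its C4, para to an oxygen.
2. Key disconnection: both C(ring)–aryl bonds are cut back to cis-3,4-bis(acetoxymethyl)-2,5-dimethoxyoxolane and two molecules of 1,2-bis(benzyloxy)benzene. The forward reaction is a two-directional Friedel–Crafts arylation; its second event joins the monoaryl methyl acetal to the arene at C5.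
3. The bis-acetal comes from furan-3,4-diyldimethanol by acetylation, oxidative 2,5-dimethoxylation and syn hydrogenation, which sets the cis C3/C4 pair.
4. Ring order: the oxolane is carried through from the furan and no ring is closed in the key step. Debenzylation finishes the synthesis.

Key step: step 4

Remark on the chemistry: the stated configuration is the achiral meso isomer (2R,3S,4R,5S): aryls cis to each other, acetoxymethyls cis to each other, each aryl trans to its neighbouring acetoxymethyl. Only relative configuration therefore has to be controlled. Compound 6 is racemic and is drawn as one enantiomer.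

**Route**

Step 1
Reactants: 1 furan-3,4-diyldimethanol
Product: 2 furan-3,4-diylbis(methylene) diacetate
Conditions: Ac2O (2.5 equiv), pyridine, DMAP (cat.), CH2Cl2, 0 °C to rt
Reagents that add atoms: acetic anhydride, CC(=O)OC(C)=O
Why: DMAP-catalysed O-acetylation (nucleophilic acyl substitution) of the two primary alcohols installs both acetates of the target at the outset and creates no stereocentre.

Step 2
Reactants: 2 furan-3,4-diylbis(methylene) diacetate
Product: 3 (2,5-dimethoxy-2,5-dihydrofuran-3,4-diyl)bis(methylene) diacetate (cis/trans acetal mixture)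
Conditions: Br2 (1.05 equiv), KOAc (2.5 equiv), MeOH, −40 to −10 °C
Reagents that add atoms: methanol, CO
Why: Clauson-Kaas oxidative 2,5-dimethoxylation (bromine adds across the furan 2,5-positions and methanol replaces both bromides via allylic oxocarbenium ions) raises both future benzylic carbons to the acetal level while the cold buffered medium spares the acetates; the acetal centres form as a mixture that is irrelevant because both are planarised in step 4.

Step 3
Reactants: 3 (2,5-dimethoxy-2,5-dihydrofuran-3,4-diyl)bis(methylene) diacetate
Product: 4 [(3R*,4S*)-2,5-dimethoxyoxolane-3,4-diyl]bis(methylene) diacetate (3,4-cis; mixture of acetal epimers)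
Conditions: H2 (50 bar), 5% Rh/Al2O3, EtOAc, rt
Reagents that add atoms: none
Why: Heterogeneous catalytic hydrogenation adds both hydrogens to one face of the ring C3=C4 bond (syn addition), so C3 and C4 are set together as the cis pair; rhodium is chosen because it is far less prone than palladium to hydrogenolyse allylic C–O bonds.

Step 4
Reactants: 4 [(3R*,4S*)-2,5-dimethoxyoxolane-3,4-diyl]bis(methylene) diacetate; 5 1,2-bis(benzyloxy)benzene (5 equiv, excess recovered)
Product: 7 meso-[(2R,3S,4R,5S)-2,5-bis[3,4-bis(benzyloxy)phenyl]oxolane-3,4-diyl]bis(methylene) diacetate, via monoaryl methyl acetal 6 (not isolated)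
Conditions: TMSOTf (0.3 equiv), CH2Cl2, −40 to 0 °C; NaHCO3 quench
Reagents that add atoms: none
Why: Acid ionises one methoxy group of 4 to a cyclic oxocarbenium ion at C2, which C4 of arene 5 (para to a benzyloxy group) attacks in a Friedel–Crafts alkylation, and loss of the second methoxy group from 6 gives the C5 oxocarbenium ion whose arylation joins the monoaryl oxolane to the second arene. The closest known reaction type is the Lewis-acid-promoted Friedel–Crafts C-arylation of 2-alkoxytetrahydrofurans and glycosyl donors by electron-rich arenes, run here in both directions on a 2,5-dimethoxyoxolane. No ring is closed, since the oxolane is preformed and only exocyclic C–C bonds are made. The new stereocentres C2 and C5 are substrate-controlled: the cis C3/C4 acetoxymethyl arms occupy one face and the adjacent acetate carbonyl can cap that face as a dioxanylium ion, so each arene should enter anti to its neighbouring arm (2,3-trans and 4,5-trans, hence 2,5-cis), and reversible acid ionisation of the electron-rich benzylic C–O bonds should funnel any epimer toward this most stable arrangement. The step needs para-regioselectivity on the arene, secured by the 1,2-dialkoxy pattern (C4 is para to one oxygen and unhindered), and a single arylation at each acetal carbon, secured by low temperature, catalytic acid and the much easier ionisation of an acetal than of a benzylic ether. Because the C3/C4 pair is meso, both enantiomers of racemic 6 should converge on the single meso product 7.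

Step 5
Reactants: 7 meso-[(2R,3S,4R,5S)-2,5-bis[3,4-bis(benzyloxy)phenyl]oxolane-3,4-diyl]bis(methylene) diacetate
Product: 8 meso-[(2R,3S,4R,5S)-2,5-bis(3,4-dihydroxyphenyl)oxolane-3,4-diyl]bis(methylene) diacetate (CNP0416169.1)
Conditions: H2 (1 atm), 10% Pd/C, EtOAc, rt; work-up under argon
Reagents that add atoms: none
Why: Palladium-catalysed hydrogenolysis of the four aryl benzyl ethers under neutral conditions should leave the alkyl acetates and, at atmospheric pressure in ethyl acetate, the ring benzylic C–O bonds intact, and touches no stereocentre.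

**Compound list**

1 | furan-3,4-diyldimethanol | OCc1cocc1CO | starting material
2 | furan-3,4-diylbis(methylene) diacetate | CC(=O)OCc1cocc1COC(C)=O | intermediate
3 | (2,5-dimethoxy-2,5-dihydrofuran-3,4-diyl)bis(methylene) diacetate (cis/trans acetal mixture) | COC1OC(OC)C(COC(C)=O)=C1COC(C)=O | intermediate
4 | [(3R*,4S*)-2,5-dimethoxyoxolane-3,4-diyl]bis(methylene) diacetate (3,4-cis; acetal epimers) | CC(=O)OC[C@@H]1[C@H](COC(C)=O)C(OC)OC1OC | intermediate
5 | 1,2-bis(benzyloxy)benzene | c1ccc(COc2ccccc2OCc2ccccc2)cc1 | starting material
6 | rac-[(2R*,3S*,4R*)-2-[3,4-bis(benzyloxy)phenyl]-5-methoxyoxolane-3,4-diyl]bis(methylene) diacetate (C5 epimers; not isolated) | CC(=O)OC[C@@H]1[C@H](COC(C)=O)C(OC)O[C@H]1c1ccc(OCc2ccccc2)c(OCc2ccccc2)c1 | intermediate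
7 | meso-[(2R,3S,4R,5S)-2,5-bis[3,4-bis(benzyloxy)phenyl]oxolane-3,4-diyl]bis(methylene) diacetate | CC(=O)OC[C@@H]1[C@H](COC(C)=O)[C@@H](c2ccc(OCc3ccccc3)c(OCc3ccccc3)c2)O[C@H]1c1ccc(OCc2ccccc2)c(OCc2ccccc2)c1 | intermediate
8 | meso-[(2R,3S,4R,5S)-2,5-bis(3,4-dihydroxyphenyl)oxolane-3,4-diyl]bis(methylene) diacetate | CC(=O)OC[C@@H]1[C@H](COC(C)=O)[C@@H](c2ccc(O)c(O)c2)O[C@H]1c1ccc(O)c(O)c1 | target

**Step count**

Total steps: 5. Longest linear sequence: 5 steps (1 → 2 → 3 → 4 → 7 → 8).

**Steps most likely to fail, with fallbacks**

Step 4. What may go wrong: acid ionisation of the newly formed benzylic C–O bonds, leading to ring opening and a second arylation at the same carbon; loss of methanol toward the furan; or incomplete facial control in the second arylation. The fallback sets out from 4 and returns at 7. It brings the aryl group in as a preformed organozinc under non-acidic conditions, a C-glycosylation-type coupling of a 2-halo-oxolane with an arylzinc. Compound 4 would be treated with bromotrimethylsilane (CH2Cl2, 0 °C) to give [(3R*,4S*)-2,5-dibromooxolane-3,4-diyl]bis(methylene) diacetate F1, used crude. Separately, commercial 4-bromo-1,2-bis(benzyloxy)benzene (Brc1ccc(OCc2ccccc2)c(OCc2ccccc2)c1) would be converted by bromine–lithium exchange (n-BuLi, THF, −78 °C) into [3,4-bis(benzyloxy)phenyl]lithium F2, and then with ZnBr2 into [3,4-bis(benzyloxy)phenyl]zinc bromide F3. F1 and F3 (toluene–THF, −20 °C to rt) should couple through the monoaryl bromide F4 to give 7. Each aryl should enter anti to the neighbouring acetoxymethyl arm, and the position of the C–Zn bond fixes the regiochemistry on the arene.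

Step 3. What may go wrong: slow saturation of the tetrasubstituted ring alkene, with competing hydrogenolysis of the allylic C–O bonds (acetate or acetal). The fallback sets out from 1 and returns at 4. Compound 1 would be dimethoxylated directly (Br2, KOAc, MeOH, −40 °C) to (2,5-dimethoxy-2,5-dihydrofuran-3,4-diyl)dimethanol F5. Hydroxyl-directed homogeneous hydrogenation ([Ir(cod)(PCy3)(py)]PF6, H2, CH2Cl2, rt) is effective for tetrasubstituted allylic alcohols and does not cleave allylic C–O bonds. It should give the cis-diol [(3R*,4S*)-2,5-dimethoxyoxolane-3,4-diyl]dimethanol F6. Acetylation (Ac2O, pyridine, DMAP) then returns to 4.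

Step 5. What may go wrong: hydrogenolytic opening of the oxolane at its benzylic C–O bonds during debenzylation. The fallback sets out from 4 and returns at 8. It carries the phenols as allyl ethers, so that no hydrogenation is needed at the end. Compound 4 and commercial 1,2-bis(allyloxy)benzene (C=CCOc1ccccc1OCC=C), under the conditions of step 4, should give, via the allyl-series monoaryl methyl acetal F7, the tetra-allyl ether [(2R,3S,4R,5S)-2,5-bis[3,4-bis(allyloxy)phenyl]oxolane-3,4-diyl]bis(methylene) diacetate F8. Tsuji–Trost deallylation (Pd(PPh3)4 cat., morpholine, THF, rt) should then give 8 with the acetates untouched.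

Further compounds
F1 | step 4 | [(3R*,4S*)-2,5-dibromooxolane-3,4-diyl]bis(methylene) diacetate | CC(=O)OC[C@@H]1[C@H](COC(C)=O)C(Br)OC1Br
F2 | step 4 | [3,4-bis(benzyloxy)phenyl]lithium | [Li]c1ccc(OCc2ccccc2)c(OCc2ccccc2)c1
F3 | step 4 | [3,4-bis(benzyloxy)phenyl]zinc bromide | Br[Zn]c1ccc(OCc2ccccc2)c(OCc2ccccc2)c1
F4 | step 4 | rac-[(2R*,3S*,4R*)-2-[3,4-bis(benzyloxy)phenyl]-5-bromooxolane-3,4-diyl]bis(methylene) diacetate | CC(=O)OC[C@@H]1[C@H](COC(C)=O)C(Br)O[C@H]1c1ccc(OCc2ccccc2)c(OCc2ccccc2)c1
F5 | step 3 | (2,5-dimethoxy-2,5-dihydrofuran-3,4-diyl)dimethanol | COC1OC(OC)C(CO)=C1CO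
F6 | step 3 | [(3R*,4S*)-2,5-dimethoxyoxolane-3,4-diyl]dimethanol | OC[C@@H]1[C@H](CO)C(OC)OC1OC
F7 | step 5 | rac-[(2R*,3S*,4R*)-2-[3,4-bis(allyloxy)phenyl]-5-methoxyoxolane-3,4-diyl]bis(methylene) diacetate | CC(=O)OC[C@@H]1[C@H](COC(C)=O)C(OC)O[C@H]1c1ccc(OCC=C)c(OCC=C)c1
F8 | step 5 | meso-[(2R,3S,4R,5S)-2,5-bis[3,4-bis(allyloxy)phenyl]oxolane-3,4-diyl]bis(methylene) diacetate | CC(=O)OC[C@@H]1[C@H](COC(C)=O)[C@@H](c2ccc(OCC=C)c(OCC=C)c2)O[C@H]1c1ccc(OCC=C)c(OCC=C)c1
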